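Bromophycolide A is cut at the C10–Br and C11–O bonds of its chain bromohydrin. Because the C11 oxygen and C14, the oxygen-bearing CH of the 15-membered lactone (ring M), stand in a 1,4 relation, C14 is carried as a carboxylic acid. One catalytic, enantioselective 5-exo bromolactonization of an E C10=C11 alkene then places bromine on C10 and oxygen on C11 anti to each other and stores both as a γ-lactone. The precursor is the achiral, acyclic (E)-4-methylnon-4-en-8-ynoic acid. Its alkyne later becomes C6=C7, from which the bromocyclohexene (ring A) is closed, and the arene (ring B) is attached by Negishi couplings.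

Key step: step 5

Numbering used below: C1 = benzylic CH2; C2=C3 = alkene of ring A; C6 = ring CHBr; C7 = quaternary ring carbon; C10 = chain CHBr; C11 = tertiary carbinol; C14 = ester CH; C15 = CMe2Br; ring B = arene; ring M = macrolactone.

Assumption: the quinidine-derived amino-thiocarbamate is taken as the pseudoenantiomer that delivers Br+ to the Re face of C10; if the sense proves opposite, the quinine-derived catalyst is used with no other change.

Step 1
Reactants: 1 pent-4-yn-1-ol
Product: 2 pent-4-ynal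
Conditions: TEMPO (10 mol%), PhI(OAc)2, CH2Cl2, rt
Reagents that add atoms: none
Why: Nitroxyl-catalysed alcohol oxidation stops at the aldehyde and does not touch the terminal alkyne.

Step 2
Reactants: 2 pent-4-ynal; 3 isopropenylmagnesium bromide
Product: 4 2-methylhept-1-en-6-yn-3-ol (racemic)
Conditions: THF, −78 → 0 °C; then H2O (aq. NH4Cl work-up)
Reagents that add atoms: none
Why: Grignard 1,2-addition to the aldehyde is far faster than deprotonation of the alkyne at low temperature, and the carbinol stereocentre needs no control because it is destroyed in step 3.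

Step 3
Reactants: 4 2-methylhept-1-en-6-yn-3-ol; 5 triethyl orthoacetate
Product: 7 ethyl (4E)-4-methylnon-4-en-8-ynoate, via ketene acetal 6 (not isolated)
Conditions: EtCO2H (cat.), 140 °C, EtOH distilled off
Reagents that add atoms: none
Why: Johnson–Claisen rearrangement through a chair transition state with the butynyl chain equatorial should give the E trisubstituted alkene.

Step 4
Reactants: 7 ethyl (4E)-4-methylnon-4-en-8-ynoate
Product: 8 (4E)-4-methylnon-4-en-8-ynoic acid
Conditions: LiOH, THF/H2O, rt; then aq. HCl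
Reagents that add atoms: lithium hydroxide, [Li+].[OH-]
Why: Saponification of an unhindered ethyl ester leaves alkene geometry and alkyne unchanged.

Step 5
Reactants: 8 (4E)-4-methylnon-4-en-8-ynoic acid
Product: 9 (5S)-5-[(1R)-1-bromopent-4-yn-1-yl]-5-methyloxolan-2-one
Conditions: NBS (1.1 equiv), quinidine-derived amino-thiocarbamate catalyst (10 mol%), CHCl3/toluene, −78 °C, dark
Reagents that add atoms: N-bromosuccinimide, O=C1CCC(=O)N1Br
Why: The thiocarbamate sulfur of the catalyst takes up Br+ from NBS while its quinuclidine nitrogen holds the carboxylic acid, so the bromiranium ion forms on the Re face of C10 and is opened at once by the carboxylate at the tertiary carbon C11 (anti addition). The closest known reaction type is the amino-thiocarbamate-catalysed enantioselective bromolactonization of 4-substituted alk-4-enoic acids. The oxolan-2-one ring closes in the 5-exo mode. The absolute configuration at C10 and C11 is fixed by the chiral catalyst alone, since the substrate has no stereocentre, and the relative (10R,11S) configuration follows from anti addition across the E alkene. The step needs Markovnikov regioselectivity and chemoselectivity for the alkene over the alkyne: the methyl group on C11 stabilises positive charge there and makes the five-membered closure the low-energy path, and the terminal alkyne is much less nucleophilic towards NBS than the trisubstituted alkene.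

Step 6
Reactants: 9 (5S)-5-[(1R)-1-bromopent-4-yn-1-yl]-5-methyloxolan-2-one
Product: 11 (5S)-5-[(1R,4E)-1-bromo-5-iodo-4-methylpent-4-en-1-yl]-5-methyloxolan-2-one, via alkenylalane 10 (not isolated)
Conditions: Me3Al, Cp2ZrCl2 (20 mol%), H2O (1 equiv), CH2Cl2, −20 °C; then I2, THF, −20 → 0 °C
Reagents that add atoms: trimethylaluminium, C[Al](C)C; iodine, [I][I]
Why: Zirconium-catalysed syn carboalumination (Negishi) puts methyl on C7 and aluminium on C6, and iodinolysis with retention gives the E iodide; the water-accelerated variant runs at −20 °C, where Me3Al should spare the lactone and the secondary bromide.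

Step 7
Reactants: 12 4-bromo-2-methylphenol
Product: 13 (4-bromo-2-methylphenoxy)tri(propan-2-yl)silane
Conditions: i-Pr3SiCl, imidazole, DMF, rt
Reagents that add atoms: chlorotri(propan-2-yl)silane, CC(C)[Si](Cl)(C(C)C)C(C)C
Why: Standard phenol silylation; the bulky aryl silyl ether tolerates organozinc, Grignard and dilute acid, and its shielded oxygen should not trap the cation of step 17.

Step 8
Reactants: 13 (4-bromo-2-methylphenoxy)tri(propan-2-yl)silane
Product: 14 [4-bromo-2-(bromomethyl)phenoxy]tri(propan-2-yl)silane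
Conditions: NBS, AIBN (cat.), PhCF3, 80 °C
Reagents that add atoms: N-bromosuccinimide, O=C1CCC(=O)N1Br
Why: Wohl–Ziegler radical bromination takes place at the only benzylic C–H position.

Step 9
Reactants: 15 4-(trimethylsilyl)but-3-yn-1-ol
Product: 16 tert-butyldimethyl{[4-(trimethylsilyl)but-3-yn-1-yl]oxy}silane
Conditions: t-BuMe2SiCl, imidazole, CH2Cl2, rt
Reagents that add atoms: tert-butyl(chloro)dimethylsilane, CC(C)(C)[Si](C)(C)Cl
Why: Silylation of a primary alcohol protects it from the Grignard reagent of step 10.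

Step 10
Reactants: 16 tert-butyldimethyl{[4-(trimethylsilyl)but-3-yn-1-yl]oxy}silane
Product: 18 tert-butyl{[(3E)-4-iodo-3-methyl-4-(trimethylsilyl)but-3-en-1-yl]oxy}dimethylsilane, via alkenylmagnesium bromide 17 (not isolated)
Conditions: MeMgBr, Ni(acac)2 (10 mol%), Me3Al (10 mol%), THF, rt; then I2, −78 → 0 °C
Reagents that add atoms: methylmagnesium bromide, C[Mg]Br; iodine, [I][I]
Why: Nickel-catalysed syn carbomagnesiation of a silylalkyne places methyl on C3 and magnesium on the silicon-bearing C2, and iodinolysis proceeds with retention; the alkene geometry is not critical because silicon is lost in step 17 and both geometries converge.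

Step 11
Reactants: 14 [4-bromo-2-(bromomethyl)phenoxy]tri(propan-2-yl)silane; 18 tert-butyl{[(3E)-4-iodo-3-methyl-4-(trimethylsilyl)but-3-en-1-yl]oxy}dimethylsilane
Product: 20 {4-bromo-2-[(2Z)-5-{[tert-butyl(dimethyl)silyl]oxy}-3-methyl-2-(trimethylsilyl)pent-2-en-1-yl]phenoxy}tri(propan-2-yl)silane, via benzylzinc bromide 19 (not isolated)
Conditions: 14, Zn dust, LiCl, THF, 0 °C → rt; then 18, Pd(PPh3)4 (5 mol%), THF, 40 °C
Reagents that add atoms: none
Why: Zinc inserts only into the benzylic C–Br bond, and Negishi coupling at the alkenyl iodide (retention of geometry) should be much faster than oxidative addition into the electron-rich aryl bromide.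

Step 12
Reactants: 20 {4-bromo-2-[(2Z)-5-{[tert-butyl(dimethyl)silyl]oxy}-3-methyl-2-(trimethylsilyl)pent-2-en-1-yl]phenoxy}tri(propan-2-yl)silane
Product: 21 (3Z)-5-{5-bromo-2-[tri(propan-2-yl)silyloxy]phenyl}-3-methyl-4-(trimethylsilyl)pent-3-en-1-ol
Conditions: camphorsulfonic acid (cat.), MeOH/CH2Cl2, 0 °C
Reagents that add atoms: none
Why: Acid-catalysed methanolysis removes the primary alkyl silyl ether, whereas the aryl silyl ether and the fully substituted alkenylsilane are stable to dilute acid.

Step 13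
Reactants: 21 (3Z)-5-{5-bromo-2-[tri(propan-2-yl)silyloxy]phenyl}-3-methyl-4-(trimethylsilyl)pent-3-en-1-ol
Product: 22 {4-bromo-2-[(2Z)-5-iodo-3-methyl-2-(trimethylsilyl)pent-2-en-1-yl]phenoxy}tri(propan-2-yl)silane
Conditions: I2, PPh3, imidazole, CH2Cl2, 0 °C
Reagents that add atoms: iodine, [I][I]
Why: Appel-type iodination converts the primary alcohol by SN2 displacement of its alkoxyphosphonium ion.

Step 14
Reactants: 22 {4-bromo-2-[(2Z)-5-iodo-3-methyl-2-(trimethylsilyl)pent-2-en-1-yl]phenoxy}tri(propan-2-yl)silane; 11 (5S)-5-[(1R,4E)-1-bromo-5-iodo-4-methylpent-4-en-1-yl]-5-methyloxolan-2-one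
Product: 24 (5S)-5-[(1R,4E,8Z)-1-bromo-10-{5-bromo-2-[tri(propan-2-yl)silyloxy]phenyl}-4,8-dimethyl-9-(trimethylsilyl)deca-4,8-dien-1-yl]-5-methyloxolan-2-one, via alkylzinc iodide 23 (not isolated)
Conditions: 22, Zn dust, LiCl, THF, 40 °C; then 11, PdCl2(dppf) (5 mol%), THF, rt
Reagents that add atoms: none
Why: Negishi sp3–sp2 coupling forms C5–C6 with retention of the E geometry; alkylzinc halides tolerate the lactone and the secondary bromide, and the alkenyl iodide should react well before the aryl bromide.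

Step 15
Reactants: 24 (5S)-5-[(1R,4E,8Z)-1-bromo-10-{5-bromo-2-[tri(propan-2-yl)silyloxy]phenyl}-4,8-dimethyl-9-(trimethylsilyl)deca-4,8-dien-1-yl]-5-methyloxolan-2-one
Product: 25 (6R,7R)-6,7-epoxide of 24
Conditions: D-fructose-derived Shi ketone (30 mol%), KHSO5 (as 2KHSO5·KHSO4·K2SO4), K2CO3, Bu4NHSO4, MeCN/CH2(OMe)2/aq. Na2B4O7 buffer, 0 °C
Reagents that add atoms: potassium peroxymonosulfate (KHSO5), [K+].[O-]S(=O)(=O)OO
Why: Shi epoxidation: the chiral dioxirane attacks the E trisubstituted C6=C7 alkene through its spiro transition state and should set (6R,7R) under reagent control, whereas the tetrasubstituted, silyl-shielded C2=C3 alkene has no small substituent to fit that transition state.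

Step 16
Reactants: 25 (6R,7R)-6,7-epoxide of 24
Product: 26 (6S,7R)-6-bromo-7-hydroxy bromohydrin
Conditions: Li2NiBr4, THF, 0 °C → rt; then H2O
Reagents that add atoms: dilithium tetrabromonickelate (Li2NiBr4), [Li+].[Li+].[Ni+2].[Br-].[Br-].[Br-].[Br-]
Why: Soft bromide opens the weakly activated epoxide by SN2 at the less substituted carbon C6 with inversion, which should give the anti (6S,7R) bromohydrin with the C7–O bond untouched.

Step 17
Reactants: 26 (6S,7R)-6-bromo-7-hydroxy bromohydrin
Product: 27 (5S)-5-[(1R)-1-bromo-3-{(1S,6S)-6-bromo-2-({5-bromo-2-[tri(propan-2-yl)silyloxy]phenyl}methyl)-1,3-dimethylcyclohex-2-en-1-yl}propyl]-5-methyloxolan-2-one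
Conditions: Tf2O, 2,6-di-tert-butyl-4-methylpyridine, CH2Cl2, −78 → −40 °C
Reagents that add atoms: none
Why: Proposed new method: triflation turns the tertiary C7 hydroxyl into a nucleofuge that leaves with anchimeric assistance from the anti C6 bromine (inversion at C7), and the resulting enantiopure bromiranium ion is opened at C7, again with inversion, by C2 of the alkenylsilane in a chair-like 6-endo closure of ring A, after which the β-silyl cation at C3 loses Me3Si+ so that the alkene can only end at C2=C3 and C7 becomes S (net retention) next to the unchanged (6S) C–Br centre; the closest known reaction types are the enantiospecific capture of bromiranium ions generated from enantiopure bromohydrin derivatives and vinylsilane-terminated cation–olefin cyclizations.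

Step 18
Reactants: 27 ring-A bromolactone
Product: 28 (4S,5R)-5-bromo-7-{(1S,6S)-6-bromo-2-({5-bromo-2-[tri(propan-2-yl)silyloxy]phenyl}methyl)-1,3-dimethylcyclohex-2-en-1-yl}-4-hydroxy-N-methoxy-N,4-dimethylheptanamide
Conditions: MeNH(OMe)·HCl, Me3Al, CH2Cl2, 0 °C → rt; crude product used at once
Reagents that add atoms: N,O-dimethylhydroxylamine hydrochloride, CNOC.Cl
Why: Aluminium-amide aminolysis (Weinreb amide formation) opens the γ-lactone at C14, while aryl bromide, aryl silyl ether and alkyl bromides are inert to the reagent.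

Step 19
Reactants: 28 hydroxy Weinreb amide
Product: 29 11-O-triethylsilyl Weinreb amide
Conditions: Et3SiOTf, 2,6-lutidine, CH2Cl2, −78 → 0 °C
Reagents that add atoms: triethylsilyl trifluoromethanesulfonate, CC[Si](CC)(CC)OS(=O)(=O)C(F)(F)F
Why: Silyl triflates silylate hindered tertiary alcohols with a non-nucleophilic base that cannot close the C10/C11 bromohydrin to an epoxide, and the ether blocks relactonization and epoxide formation in steps 20 to 22.

Step 20
Reactants: 29 11-O-triethylsilyl Weinreb amide; 3 isopropenylmagnesium bromide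
Product: 30 isopropenyl ketone (C14 ketone)
Conditions: THF, −20 → 0 °C; then H2O (aq. NH4Cl work-up)
Reagents that add atoms: none
Why: Weinreb ketone synthesis: the chelated tetrahedral intermediate prevents over-addition, and the aryl and alkyl bromides do not exchange with the alkenyl Grignard reagent at this temperature.

Step 21
Reactants: 30 isopropenyl ketone
Product: 31 (14S)-allylic alcohol
Conditions: (R)-2-methyl-CBS-oxazaborolidine (20 mol%), catecholborane, toluene, −78 °C
Reagents that add atoms: none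
Why: CBS reduction with the isopropenyl group as the large and the CH2 chain as the small ketone substituent should give the (14S) alcohol under reagent control, and catecholborane does not hydroborate the alkenes at this temperature.

Step 22
Reactants: 31 (14S)-allylic alcohol
Product: 32 macrolactone with isopropenyl group on C14 (11-O-SiEt3, aryl O-Si(i-Pr)3)
Conditions: Pd(OAc)2 (10 mol%), Xantphos (12 mol%), CO (1 atm), Et3N, toluene, 100 °C, slow addition to high dilution
Reagents that add atoms: carbon monoxide, [C-]#[O+]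
Why: Palladium-catalysed carbonylative macrolactonization: zerovalent palladium adds to the aryl C–Br bond, CO inserts and the C14 hydroxyl cleaves the acylpalladium species to close the 15-membered ring M, while the silylated C11 oxygen cannot compete and unactivated secondary alkyl bromides should not add to the catalyst.

Step 23
Reactants: 32 macrolactone with isopropenyl group on C14
Product: 33 bis-silyl ether of bromophycolide A
Conditions: Co(acac)2 (cat.), t-BuOOH (cat.), Et3SiH, TsBr, n-PrOH, rt
Reagents that add atoms: 4-methylbenzenesulfonyl bromide, Cc1ccc(cc1)S(=O)(=O)Br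
Why: Mukaiyama-type hydrogen-atom-transfer hydrobromination: a cobalt hydride gives H• to the terminal CH2 of the 1,1-disubstituted alkene and the tertiary C15 radical takes bromine from TsBr (Markovnikov), whereas the tetrasubstituted ring-A alkene is too hindered for hydrogen-atom transfer, and C15 is not a stereocentre.

Step 24
Reactants: 33 bis-silyl ether of bromophycolide A
Product: 34 bromophycolide A
Conditions: HF·pyridine, THF, 0 °C → rt
Reagents that add atoms: none
Why: Fluoride desilylation under mildly acidic conditions removes the aryl and the tertiary silyl ether without forming an alkoxide next to C10–Br, so neither epoxide closure nor loss of the tertiary bromide is expected.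

Compound list
1 | pent-4-yn-1-ol | OCCCC#C | starting material
2 | pent-4-ynal | O=CCCC#C | intermediate
3 | isopropenylmagnesium bromide | CC(=C)[Mg]Br | starting material
4 | 2-methylhept-1-en-6-yn-3-ol (racemic) | CC(=C)C(O)CCC#C | intermediate
5 | triethyl orthoacetate | CCOC(C)(OCC)OCC | starting material
6 | 3-[(1-ethoxyethenyl)oxy]-2-methylhept-1-en-6-yne (ketene acetal) | C=C(OCC)OC(CCC#C)C(C)=C | intermediate (not isolated)
7 | ethyl (4E)-4-methylnon-4-en-8-ynoate | CCOC(=O)CC/C(C)=C/CCC#C | intermediate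
8 | (4E)-4-methylnon-4-en-8-ynoic acid | OC(=O)CC/C(C)=C/CCC#C | intermediate
9 | (5S)-5-[(1R)-1-bromopent-4-yn-1-yl]-5-methyloxolan-2-one | O=C1CC[C@](C)(O1)[C@H](Br)CCC#C | intermediate
10 | dimethyl{(1E,5R)-5-bromo-2-methyl-5-[(2S)-2-methyl-5-oxooxolan-2-yl]pent-1-en-1-yl}alumane | O=C1CC[C@](C)(O1)[C@H](Br)CC/C(C)=C/[Al](C)C | intermediate (not isolated)
11 | (5S)-5-[(1R,4E)-1-bromo-5-iodo-4-methylpent-4-en-1-yl]-5-methyloxolan-2-one | O=C1CC[C@](C)(O1)[C@H](Br)CC/C(C)=C/I | intermediate
12 | 4-bromo-2-methylphenol | Cc1cc(Br)ccc1O | starting material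
13 | (4-bromo-2-methylphenoxy)tri(propan-2-yl)silane | Cc1cc(Br)ccc1O[Si](C(C)C)(C(C)C)C(C)C | intermediate
14 | [4-bromo-2-(bromomethyl)phenoxy]tri(propan-2-yl)silane | BrCc1cc(Br)ccc1O[Si](C(C)C)(C(C)C)C(C)C | intermediate
15 | 4-(trimethylsilyl)but-3-yn-1-ol | C[Si](C)(C)C#CCCO | starting material
16 | tert-butyldimethyl{[4-(trimethylsilyl)but-3-yn-1-yl]oxy}silane | C[Si](C)(C)C#CCCO[Si](C)(C)C(C)(C)C | intermediate
17 | bromo[(1Z)-4-{[tert-butyl(dimethyl)silyl]oxy}-2-methyl-1-(trimethylsilyl)but-1-en-1-yl]magnesium | C[Si](C)(C)/C([Mg]Br)=C(C)\CCO[Si](C)(C)C(C)(C)C | intermediate (not isolated)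
18 | tert-butyl{[(3E)-4-iodo-3-methyl-4-(trimethylsilyl)but-3-en-1-yl]oxy}dimethylsilane | C[Si](C)(C)/C(I)=C(C)\CCO[Si](C)(C)C(C)(C)C | intermediate
19 | bromo({5-bromo-2-[tri(propan-2-yl)silyloxy]phenyl}methyl)zinc | Br[Zn]Cc1cc(Br)ccc1O[Si](C(C)C)(C(C)C)C(C)C | intermediate (not isolated)
20 | {4-bromo-2-[(2Z)-5-{[tert-butyl(dimethyl)silyl]oxy}-3-methyl-2-(trimethylsilyl)pent-2-en-1-yl]phenoxy}tri(propan-2-yl)silane | C[Si](C)(C)/C(Cc1cc(Br)ccc1O[Si](C(C)C)(C(C)C)C(C)C)=C(C)\CCO[Si](C)(C)C(C)(C)C | intermediate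
21 | (3Z)-5-{5-bromo-2-[tri(propan-2-yl)silyloxy]phenyl}-3-methyl-4-(trimethylsilyl)pent-3-en-1-ol | C[Si](C)(C)/C(Cc1cc(Br)ccc1O[Si](C(C)C)(C(C)C)C(C)C)=C(C)\CCO | intermediate
22 | {4-bromo-2-[(2Z)-5-iodo-3-methyl-2-(trimethylsilyl)pent-2-en-1-yl]phenoxy}tri(propan-2-yl)silane | C[Si](C)(C)/C(Cc1cc(Br)ccc1O[Si](C(C)C)(C(C)C)C(C)C)=C(C)\CCI | intermediate
23 | [(3Z)-5-{5-bromo-2-[tri(propan-2-yl)silyloxy]phenyl}-3-methyl-4-(trimethylsilyl)pent-3-en-1-yl](iodo)zinc | C[Si](C)(C)/C(Cc1cc(Br)ccc1O[Si](C(C)C)(C(C)C)C(C)C)=C(C)\CC[Zn]I | intermediate (not isolated)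
24 | (5S)-5-[(1R,4E,8Z)-1-bromo-10-{5-bromo-2-[tri(propan-2-yl)silyloxy]phenyl}-4,8-dimethyl-9-(trimethylsilyl)deca-4,8-dien-1-yl]-5-methyloxolan-2-one | O=C1CC[C@](C)(O1)[C@H](Br)CC/C(C)=C/CC/C(C)=C(\[Si](C)(C)C)Cc1cc(Br)ccc1O[Si](C(C)C)(C(C)C)C(C)C | intermediate
25 | (5S)-5-[(1R)-1-bromo-3-{(2R,3R)-3-[(3Z)-5-{5-bromo-2-[tri(propan-2-yl)silyloxy]phenyl}-3-methyl-4-(trimethylsilyl)pent-3-en-1-yl]-2-methyloxiran-2-yl}propyl]-5-methyloxolan-2-one | O=C1CC[C@](C)(O1)[C@H](Br)CC[C@@]2(C)O[C@@H]2CC/C(C)=C(\[Si](C)(C)C)Cc1cc(Br)ccc1O[Si](C(C)C)(C(C)C)C(C)C | intermediate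
26 | (5S)-5-[(1R,4R,5S,8Z)-1,5-dibromo-10-{5-bromo-2-[tri(propan-2-yl)silyloxy]phenyl}-4-hydroxy-4,8-dimethyl-9-(trimethylsilyl)dec-8-en-1-yl]-5-methyloxolan-2-one | O=C1CC[C@](C)(O1)[C@H](Br)CC[C@@](C)(O)[C@@H](Br)CC/C(C)=C(\[Si](C)(C)C)Cc1cc(Br)ccc1O[Si](C(C)C)(C(C)C)C(C)C | intermediate
27 | (5S)-5-[(1R)-1-bromo-3-{(1S,6S)-6-bromo-2-({5-bromo-2-[tri(propan-2-yl)silyloxy]phenyl}methyl)-1,3-dimethylcyclohex-2-en-1-yl}propyl]-5-methyloxolan-2-one | O=C1CC[C@](C)(O1)[C@H](Br)CC[C@]2(C)[C@@H](Br)CCC(C)=C2Cc3cc(Br)ccc3O[Si](C(C)C)(C(C)C)C(C)C | intermediate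
28 | (4S,5R)-5-bromo-7-{(1S,6S)-6-bromo-2-({5-bromo-2-[tri(propan-2-yl)silyloxy]phenyl}methyl)-1,3-dimethylcyclohex-2-en-1-yl}-4-hydroxy-N-methoxy-N,4-dimethylheptanamide | CON(C)C(=O)CC[C@](C)(O)[C@H](Br)CC[C@]2(C)[C@@H](Br)CCC(C)=C2Cc3cc(Br)ccc3O[Si](C(C)C)(C(C)C)C(C)C | intermediate
29 | (4S,5R)-5-bromo-7-{(1S,6S)-6-bromo-2-({5-bromo-2-[tri(propan-2-yl)silyloxy]phenyl}methyl)-1,3-dimethylcyclohex-2-en-1-yl}-N-methoxy-N,4-dimethyl-4-[(triethylsilyl)oxy]heptanamide | CON(C)C(=O)CC[C@](C)(O[Si](CC)(CC)CC)[C@H](Br)CC[C@]2(C)[C@@H](Br)CCC(C)=C2Cc3cc(Br)ccc3O[Si](C(C)C)(C(C)C)C(C)C | intermediate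
30 | (6S,7R)-7-bromo-9-{(1S,6S)-6-bromo-2-({5-bromo-2-[tri(propan-2-yl)silyloxy]phenyl}methyl)-1,3-dimethylcyclohex-2-en-1-yl}-2,6-dimethyl-6-[(triethylsilyl)oxy]non-1-en-3-one | CC(=C)C(=O)CC[C@](C)(O[Si](CC)(CC)CC)[C@H](Br)CC[C@]2(C)[C@@H](Br)CCC(C)=C2Cc3cc(Br)ccc3O[Si](C(C)C)(C(C)C)C(C)C | intermediate
31 | (3S,6S,7R)-7-bromo-9-{(1S,6S)-6-bromo-2-({5-bromo-2-[tri(propan-2-yl)silyloxy]phenyl}methyl)-1,3-dimethylcyclohex-2-en-1-yl}-2,6-dimethyl-6-[(triethylsilyl)oxy]non-1-en-3-ol | CC(=C)[C@@H](O)CC[C@](C)(O[Si](CC)(CC)CC)[C@H](Br)CC[C@]2(C)[C@@H](Br)CCC(C)=C2Cc3cc(Br)ccc3O[Si](C(C)C)(C(C)C)C(C)C | intermediate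
32 | (6S,7S,10R,11S,14S)-macrolactone: bromophycolide A skeleton with prop-1-en-2-yl in place of CMe2Br on C14, OSiEt3 on C11 and OSi(i-Pr)3 on ring B | CC1=C2Cc3cc(ccc3O[Si](C(C)C)(C(C)C)C(C)C)C(=O)O[C@H](C(C)=C)CC[C@](C)(O[Si](CC)(CC)CC)[C@H](Br)CC[C@]2(C)[C@@H](Br)CC1 | intermediate
33 | bromophycolide A 11-O-triethylsilyl ether, phenol O-tri(propan-2-yl)silyl ether | CC1=C2Cc3cc(ccc3O[Si](C(C)C)(C(C)C)C(C)C)C(=O)O[C@H](C(C)(C)Br)CC[C@](C)(O[Si](CC)(CC)CC)[C@H](Br)CC[C@]2(C)[C@@H](Br)CC1 | intermediate
34 | bromophycolide A, (6S,7S,10R,11S,14S) | CC1=C2Cc3cc(ccc3O)C(=O)O[C@H](C(C)(C)Br)CC[C@](C)(O)[C@H](Br)CC[C@]2(C)[C@@H](Br)CC1 | target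

Total step count: 24. Longest linear sequence: 17 steps (steps 1 to 6 and 14 to 24, from pent-4-yn-1-ol).

Steps most likely to fail

Step 17 (proposed new method). Ionization of the activated C7 hydroxyl may drain into proton loss from the bromiranium ion, transfer of the C10 bromine to C7 or protodesilylation faster than the sterically demanding attack of C2 on C7. The fallback uses a known halonium-induced cation–olefin cyclization that starts from the alkene instead of a bromohydrin. It sets out from 24, which is treated with Et2SBr·SbCl5Br in MeNO2 at −25 °C. Bromiranium formation at C6=C7 is then not face-selective, so 27 should form together with the (1R,6R)-diastereomeric ring-A lactone F1, from which it is separated by chromatography. This bypasses steps 15 and 16 and comes back to the route at 27.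

Step 5. Enantiofacial discrimination may be poor, because an all-alkyl trisubstituted alkene gives the catalyst less to hold than aryl-substituted acids, and Br+ transfer between alkene molecules can erode selectivity. The fallback sets the C10/C11 pair by epoxidation and SN2 opening, all known chemistry. It sets out from 7, which undergoes Shi epoxidation with the L-fructose-derived ketone to give ethyl 3-[(2S,3S)-3-(but-3-yn-1-yl)-2-methyloxiran-2-yl]propanoate F2. Li2NiBr4 in THF opens F2 at C10 with inversion to give ethyl (4S,5R)-5-bromo-4-hydroxy-4-methylnon-8-ynoate F3. Catalytic TsOH in toluene lactonizes F3, and the route is rejoined at 9.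

Step 22. Intermolecular capture of the acylpalladium intermediate (oligomerization) or reduction of the aryl bromide may outrun ring closure onto the hindered secondary alcohol. The fallback separates carbonylation from ring closure. It sets out from 31, which is hydroxycarbonylated (Pd(OAc)2, Xantphos, CO, Et3N, dioxane/H2O, 90 °C) to the seco acid F4. Shiina macrolactonization of F4 (2-methyl-6-nitrobenzoic anhydride, DMAP, toluene, high dilution) then comes back to the route at 32.

Further compounds
F1 | step 17 | (5S)-5-[(1R)-1-bromo-3-{(1R,6R)-6-bromo-2-({5-bromo-2-[tri(propan-2-yl)silyloxy]phenyl}methyl)-1,3-dimethylcyclohex-2-en-1-yl}propyl]-5-methyloxolan-2-one | O=C1CC[C@](C)(O1)[C@H](Br)CC[C@@]2(C)[C@H](Br)CCC(C)=C2Cc3cc(Br)ccc3O[Si](C(C)C)(C(C)C)C(C)C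
F2 | step 5 | ethyl 3-[(2S,3S)-3-(but-3-yn-1-yl)-2-methyloxiran-2-yl]propanoate | CCOC(=O)CC[C@]1(C)O[C@H]1CCC#C
F3 | step 5 | ethyl (4S,5R)-5-bromo-4-hydroxy-4-methylnon-8-ynoate | CCOC(=O)CC[C@](C)(O)[C@H](Br)CCC#C
F4 | step 22 | seco acid: compound 31 with CO2H in place of the aryl bromine (configuration unchanged) | CC(=C)[C@@H](O)CC[C@](C)(O[Si](CC)(CC)CC)[C@H](Br)CC[C@]2(C)[C@@H](Br)CCC(C)=C2Cc3cc(ccc3O[Si](C(C)C)(C(C)C)C(C)C)C(O)=O
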